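# Proposed total synthesis of kaempferol 3,7-di-O-sulfate (19)

## The problem

Kaempferol 3,7-di-O-sulfate 19 is a flat, achiral flavonol: a 4H-chromen-4-one (rings A and C) with a 4-hydroxyphenyl ring B at C2 and oxygen at C3, C5 and C7. It has no stereocentre, so nothing has to be controlled in three dimensions. The real task is to sort four hydroxyl groups of similar kind: O3 and O7 must become sulfate half-esters while O5 and O4' stay free. O5 sorts itself, because its hydrogen bond to the C4 carbonyl makes it the least reactive hydroxyl of a flavonol. O4' is about as reactive as O7 and needs a protecting group that can be removed without acid. The sulfate half-esters are the fragile groups: they hydrolyse in acid and on heating, so they must be installed late, carried as salts, and protonated only in the last, cold operation. Ring C should be closed onto a phloroglucinol-type ring A with the C3 oxygen already in place, since oxidising C3 of a finished 5,7-dioxygenated flavone costs steps. The feature that invites an aryne is that O1 and C4 sit on the neighbouring ring-A carbons C8a and C4a, and C4a is the one flanked by the C5 oxygen. This is the pattern in which a 3-alkoxybenzyne accepts a nucleophile at the carbon remote from oxygen and an electrophile at the carbon next to it.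

## Retrosynthesis

**19 from 18 and 17.** The last operations should touch only a counter-ion and one O–CH2Ph bond. Acid 19 is therefore traced to its disodium salt 18, and 18 to the 4'-O-benzyl ether 17. Benzyl is the one common phenol protecting group that leaves under neutral hydrogenolysis, which sulfate salts tolerate. An acetal or silyl group at O4' would need acid or fluoride at a stage where the molecule is a polar salt.

**17 from 15.** The two O–S bonds at O3 and O7 are cut together, leading to 4'-O-benzylkaempferol 15. Differentiated protection of O5 would cost a desymmetrised ring A. It is not needed, because the chelated 5-OH is the position that sulfur trioxide–amine reagents leave alone. The forward step must sulfate the enolic O3 completely without touching O5.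

**15 from 14.** The three free hydroxyls of 15 are traced to methoxymethyl (MOM) acetals in 14. These acetals survive organolithium, enolate and fluoride chemistry, help ortho-lithiation, and leave in one acidic operation that the benzyl ether survives. The forward step is plain acetal methanolysis.

**14 from 8 and 12 (through aryne 13).** The C8a–O1 and C4a–C4 bonds are cut at once. This opens ring C to the silylaryl triflate 8, which releases 3,5-bis(methoxymethoxy)benzyne 13, and the α-alkoxy aroylacetate 12. Cutting C2–C3 (Baker–Venkataraman logic) or O1–C2 (chalcone logic) would be safer but starts from an acylated phloroglucinol and usually adds the C3 oxygen by a later oxidation. Here both ring-C carbonyl-side carbons, the C3 oxygen and ring B arrive in one piece at the final oxidation level. The forward reaction must deliver the enolate oxygen to the aryne carbon remote from the acetal oxygen, and the resulting aryl anion must then close onto the ester. The orientation follows the usual behaviour of 3-alkoxyarynes. Attack through oxygen and not carbon is the unproven demand. The attacked aryne carbon has only C–H on its far side, so the aryne offers no steric help. The bias must come from the enolate: a fully substituted, acetal-bearing α-carbon, a weakly coordinated cesium counter-ion, and no proton source.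

**8 from 6, 3, 2 and 1.** The O–S bond of the triflate and the C–Si bond are cut in turn. The silicon is placed by carbamate-directed ortho-lithiation of 3, which comes from 3,5-bis(methoxymethoxy)phenol 2 and hence from phloroglucinol 1. Carbamate 6 is the isolated silylated intermediate. The symmetry of 1 means only one regiochemical question remains: lithiation at C2, between carbamate and acetal, against C4, between two acetals.

**12 from 10 and 11; 10 from 9.** The bond between the glycolate α-carbon (future C3) and the aroyl carbon (future C2) is cut. This is a crossed Claisen condensation of the enolate of methyl (methoxymethoxy)acetate 10 with 4-(benzyloxy)benzoyl chloride 11. Ester 10 is the MOM ether of methyl glycolate 9.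

## Roads not taken

**Alternative 1:** Biomimetic Claisen folding. The cut is inside ring A (C4a–C5). In the forward sense the linear methyl (E)-9-[4-(benzyloxy)phenyl]-3,5,7-trioxonon-8-enoate A1 would be treated with Mg(OMe)2 or methanolic KOH, so that its C6 carbanion closes onto the ester carbonyl and aromatises to 4-O-benzylnaringenin chalcone A2.
- Merits: polyketide Claisen cyclisations of this kind are known, so the key step has better precedent than the one chosen here. The symmetry of the new ring removes any regiochemical question.
- Weak points: A1 is a sensitive poly-β-carbonyl compound carrying a Michael acceptor. Aldol-type closure and pyrone lactonisation compete with the Claisen mode. The route spends its key step building a ring that phloroglucinol 1 supplies ready-made.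
- Further cost: A2 lacks the C3 oxygen and the pyranone. Ring C must still be closed, dehydrogenated and hydroxylated at C3, and the Algar–Flynn–Oyamada shortcut is unreliable when a 6'-hydroxyl is present. Three free ring-A phenols would then need sorting.
- Comparison: Alternative 1 is ahead on precedent for its key step. The chosen plan sets against this a product already at the flavonol oxidation level with O3 in place, and a shorter end-game.

**Alternative 2:** Three-component carbonylative annulation. The cuts are C4a–C4, C4–C3 and O1–C2. With PdCl2(PPh3)2 in Et2NH, 2-iodo-5-(methoxymethoxy)benzene-1,3-diol A3, carbon monoxide A4 and 1-(benzyloxy)-4-ethynylbenzene A5 would give an ynone that closes in situ to 4'-benzyloxy-5-hydroxy-7-(methoxymethoxy)flavone A6.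
- Merits: it forms three bonds in one pot by a known reaction class of ortho-iodophenols. It is more convergent than the chosen key step, and it delivers O5 free and O7 protected from the start. In these respects it is the better road.
- Weak points: oxidative addition of zerovalent palladium into an iodide flanked by two hydroxyls on a very electron-rich ring is slow. A3 requires desymmetrisation of an iodinated derivative of 1. Six-membered closure must beat 5-exo-dig closure. Toxic gas A4 must be handled.
- Further cost: A6 has no oxygen at C3, so an epoxidation–rearrangement sequence on an electron-rich flavone is needed before sulfation.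
- Comparison: the chosen plan sets against the better precedent of Alternative 2 a C3 oxygen carried in from methyl glycolate 9, a symmetrical ring-A precursor, and no late oxidation.

**Alternative 3:** Trifluorobenzoyl acylation and SNAr closure. The cuts are C3–C4 and C8a–O1. The lithium enolate of 1-[4-(benzyloxy)phenyl]-2-[(4-methoxybenzyl)oxy]ethan-1-one A7 would be C-acylated by 2,4,6-trifluorobenzoyl chloride A8 to the diketone A9. On warming with K2CO3, the enolate oxygen of A9 displaces an ortho fluoride to give 4'-benzyloxy-5,7-difluoro-3-(4-methoxybenzyloxy)flavone A10.
- Merits: the C3 oxygen is in place, the ring closure is an intramolecular SNAr with no ambiguity about which atom bonds to ring A, and A8 is a catalogue compound. Its ring closure is clearly safer than the one chosen here.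
- Weak points: A10 still carries two C–F bonds where the target needs C–O bonds. Two further SNAr steps with alkoxides are needed on a pyranone that is itself open to attack at C2, followed by removal of whatever groups were introduced. C- against O-acylation of the enolate of A7 must also be controlled.
- Comparison: the chosen plan sets against the safer closure of Alternative 3 a ring A that arrives with both oxygens from 1, and three acetals that leave in one operation.

Key step: step 7

Assumption: the target is taken as the free bis(hydrogen sulfate) drawn; it is approached through its disodium salt 18, and the acid is liberated only in the final cold operation.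

## Route

**Step 1**
Reactants: 1 phloroglucinol
Product: 2 3,5-bis(methoxymethoxy)phenol
Conditions: MOMCl (2.0 equiv), i-Pr2NEt (2.2 equiv), DMF, 0 °C to rt; chromatography
Reagents that add atoms: chloromethyl methyl ether, COCCl
Why: Williamson-type O-alkylation of the phenoxide by the chloromethyl ether; two of three equivalent hydroxyls are capped statistically on the cheapest material of the route, and the mono-, bis- and tris-ethers differ enough in polarity to be separated.

**Step 2**
Reactants: 2 3,5-bis(methoxymethoxy)phenol
Product: 3 3,5-bis(methoxymethoxy)phenyl N-isopropylcarbamate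
Conditions: i-PrNCO (1.3 equiv), NEt3 (cat.), CH2Cl2, rt
Reagents that add atoms: isopropyl isocyanate, CC(C)N=C=O
Why: Base-catalysed addition of a phenol to an isocyanate (carbamoylation); the N-monoalkyl carbamate is a strong ortho-director after N-silylation and can later be removed by mild E1cB cleavage.

**Step 3**
Reactants: 3 3,5-bis(methoxymethoxy)phenyl N-isopropylcarbamate
Product: 6 3,5-bis(methoxymethoxy)-2-(trimethylsilyl)phenyl N-isopropylcarbamate, via N-silyl carbamate 4 (not isolated), via N-silyl arylsilane 5 (not isolated)
Conditions: t-BuMe2SiOTf (1.1 equiv), TMEDA, Et2O, 0 °C to rt; n-BuLi (2.2 equiv), TMEDA, −78 °C; Me3SiCl, −78 °C to rt; aq. NaHSO4, 0 °C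
Reagents that add atoms: tert-butyldimethylsilyl trifluoromethanesulfonate (its silicon is carried in 4 and 5 only), CC(C)(C)[Si](C)(C)OS(=O)(=O)C(F)(F)F; chlorotrimethylsilane, C[Si](C)(C)Cl
Why: Directed ortho-metalation; transient N-silylation masks the N–H, and the O-carbamate (the strongest director present) together with the neighbouring acetal oxygen should deliver lithium to C2 (C2 and C6 are equivalent) in preference to C4 between the two weaker acetal directors. The aryllithium is silylated and the N–Si bond is hydrolysed on work-up.

**Step 4**
Reactants: 6 3,5-bis(methoxymethoxy)-2-(trimethylsilyl)phenyl N-isopropylcarbamate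
Product: 8 3,5-bis(methoxymethoxy)-2-(trimethylsilyl)phenyl trifluoromethanesulfonate, via silylphenol 7 (not isolated)
Conditions: DBU (1.5 equiv), Et2NH (1.2 equiv), MeCN, 40 °C; then PhNTf2 (1.5 equiv), rt
Reagents that add atoms: N-phenylbis(trifluoromethanesulfonimide), O=S(=O)(N(c1ccccc1)S(=O)(=O)C(F)(F)F)C(F)(F)F
Why: E1cB cleavage of the N-monosubstituted carbamate (the isocyanate is scavenged by Et2NH) frees the phenoxide, which is O-sulfonylated in the same flask; this is the standard close of a silylaryl triflate synthesis and leaves acetals and the aryl–silicon bond untouched.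

**Step 5**
Reactants: 9 methyl glycolate
Product: 10 methyl 2-(methoxymethoxy)acetate
Conditions: MOMCl (1.2 equiv), i-Pr2NEt (1.5 equiv), CH2Cl2, 0 °C to rt
Reagents that add atoms: chloromethyl methyl ether, COCCl
Why: O-alkylation of a primary alcohol with a chloromethyl ether under amine base (acetal protection); the ester is inert to these conditions.

**Step 6**
Reactants: 10 methyl 2-(methoxymethoxy)acetate; 11 4-(benzyloxy)benzoyl chloride
Product: 12 methyl 3-[4-(benzyloxy)phenyl]-2-(methoxymethoxy)-3-oxopropanoate (racemic, enolisable)
Conditions: LiN(SiMe3)2 (2.1 equiv), THF, −78 °C; then 11 (1.0 equiv), −78 to 0 °C; aq. NH4Cl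
Reagents that add atoms: none
Why: Crossed Claisen condensation (C-acylation of a lithium ester enolate by an acid chloride); the second equivalent of base converts the more acidic β-keto ester into its enolate and so stops a second acylation. The new stereocentre is racemic and is erased in step 7.

**Step 7**
Reactants: 8 3,5-bis(methoxymethoxy)-2-(trimethylsilyl)phenyl trifluoromethanesulfonate; 12 methyl 3-[4-(benzyloxy)phenyl]-2-(methoxymethoxy)-3-oxopropanoate
Product: 14 2-[4-(benzyloxy)phenyl]-3,5,7-tris(methoxymethoxy)-4H-chromen-4-one, via 3,5-bis(methoxymethoxy)benzyne 13 (not isolated)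
Conditions: CsF (4 equiv), THF, 65 °C (sealed); 12 stirred with CsF first, then 8 (1.5 equiv) added slowly
Reagents that add atoms: none
Why: Proposed new method: fluoride attack at silicon in 8 triggers 1,2-elimination of triflate to aryne 13, while CsF has already converted 12 into its cesium enolate. The enolate is proposed to bond through its ketone-derived oxygen to the aryne carbon remote from the C3 acetal oxygen (future C8a), which places the carbanion on the carbon next to that oxygen (future C4a). In the U-shaped enolate the ester lies cis to the attacking oxygen, so the aryl anion reaches the ester carbonyl in a 6-exo-trig addition–elimination, expels methoxide and closes ring C; no stereocentre is formed and that of 12 disappears. The closest known reaction type is the CsF-mediated coupling of silylaryl triflates with salicylate esters to xanthones (phenoxide O-arylation, then intramolecular acyl capture); using an enolate oxygen in place of a phenoxide is not established, since β-keto esters normally bond to arynes through carbon. The regioselectivity is expected from aryne distortion by the inductively withdrawing acetal oxygen, which makes the remote carbon the electrophilic one and stabilises the charge at the near one. The chemoselectivity rests on the enolate: its α-carbon is fully substituted and carries the acetal oxygen, so C-arylation would have to build a congested quaternary centre, whereas the oxygen of a weakly coordinated cesium enolate in THF is exposed. The attacked aryne carbon has only C–H on its far side, so the aryne gives no steric help, and this O-against-C preference is the unproven point. Pre-forming the enolate, avoiding acidic solvents and keeping the aryne at low steady-state concentration are meant to make acyl capture faster than protonation of the aryl anion.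

**Step 8**
Reactants: 14 2-[4-(benzyloxy)phenyl]-3,5,7-tris(methoxymethoxy)-4H-chromen-4-one
Product: 15 2-[4-(benzyloxy)phenyl]-3,5,7-trihydroxy-4H-chromen-4-one (4'-O-benzylkaempferol)
Conditions: 3 M HCl, MeOH–THF, 50 °C
Reagents that add atoms: none
Why: Acid-catalysed acetal exchange with methanol removes all three MOM groups; the benzyl aryl ether and the flavonol core are stable to dilute methanolic HCl.

**Step 9**
Reactants: 15 4'-O-benzylkaempferol
Product: 17 disodium 4'-O-benzylkaempferol 3,7-disulfate, via bis(pyridinium) disulfate 16 (not isolated)
Conditions: SO3·pyridine (8 equiv), pyridine, 40 °C; then aq. NaHCO3 to pH 8; Sephadex LH-20 or C18 chromatography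
Reagents that add atoms: sulfur trioxide–pyridine complex, [O-]S(=O)(=O)[n+]1ccccc1; sodium hydrogen carbonate, [Na+].OC([O-])=O
Why: O-sulfation of phenolic and enolic hydroxyls with an SO3–amine complex; O7 and O3 should react, while O5 is held in a six-membered hydrogen bond to the C4 carbonyl and is the hydroxyl that such reagents leave unsulfated in flavonols. Neutralisation fixes the half-esters as stable sodium salts.

**Step 10**
Reactants: 17 disodium 4'-O-benzylkaempferol 3,7-disulfate
Product: 18 disodium kaempferol 3,7-disulfate
Conditions: H2 (1 atm), 10% Pd/C, MeOH–H2O, rt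
Reagents that add atoms: none
Why: Hydrogenolysis of a benzyl aryl ether over Pd/C under neutral conditions; sulfate monoester salts are inert to it and the pyranone double bond of a flavonol is not reduced at atmospheric pressure.

**Step 11**
Reactants: 18 disodium kaempferol 3,7-disulfate
Product: 19 kaempferol 3,7-di-O-sulfate [5-hydroxy-2-(4-hydroxyphenyl)-4-oxo-4H-chromene-3,7-diyl bis(hydrogen sulfate)]
Conditions: 1 M HCl to pH 1, H2O, 0 °C; C18 solid-phase extraction (0.01 M HCl then H2O wash, MeOH elution); concentration below 20 °C, lyophilisation
Reagents that add atoms: none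
Why: Proton-for-sodium exchange; the aromatic disulfate is retained on reversed phase while NaCl and excess HCl are washed out. The operation is done cold and quickly because aryl hydrogen sulfates hydrolyse under acid catalysis.

## Compound list

1 | phloroglucinol | Oc1cc(O)cc(O)c1 | starting material
2 | 3,5-bis(methoxymethoxy)phenol | COCOc1cc(O)cc(OCOC)c1 | intermediate
3 | 3,5-bis(methoxymethoxy)phenyl N-isopropylcarbamate | CC(C)NC(=O)Oc1cc(OCOC)cc(OCOC)c1 | intermediate
4 | 3,5-bis(methoxymethoxy)phenyl N-(tert-butyldimethylsilyl)-N-isopropylcarbamate | CC(C)N(C(=O)Oc1cc(OCOC)cc(OCOC)c1)[Si](C)(C)C(C)(C)C | intermediate (not isolated)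
5 | 3,5-bis(methoxymethoxy)-2-(trimethylsilyl)phenyl N-(tert-butyldimethylsilyl)-N-isopropylcarbamate | CC(C)N(C(=O)Oc1cc(OCOC)cc(OCOC)c1[Si](C)(C)C)[Si](C)(C)C(C)(C)C | intermediate (not isolated)
6 | 3,5-bis(methoxymethoxy)-2-(trimethylsilyl)phenyl N-isopropylcarbamate | CC(C)NC(=O)Oc1cc(OCOC)cc(OCOC)c1[Si](C)(C)C | intermediate
7 | 3,5-bis(methoxymethoxy)-2-(trimethylsilyl)phenol | COCOc1cc(O)c([Si](C)(C)C)c(OCOC)c1 | intermediate (not isolated)
8 | 3,5-bis(methoxymethoxy)-2-(trimethylsilyl)phenyl trifluoromethanesulfonate | C[Si](C)(C)c1c(OCOC)cc(OCOC)cc1OS(=O)(=O)C(F)(F)F | intermediate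
9 | methyl glycolate | COC(=O)CO | starting material
10 | methyl 2-(methoxymethoxy)acetate | COCOCC(=O)OC | intermediate
11 | 4-(benzyloxy)benzoyl chloride | O=C(Cl)c1ccc(OCc2ccccc2)cc1 | starting material
12 | methyl 3-[4-(benzyloxy)phenyl]-2-(methoxymethoxy)-3-oxopropanoate (racemic) | COC(=O)C(OCOC)C(=O)c1ccc(OCc2ccccc2)cc1 | intermediate
13 | 3,5-bis(methoxymethoxy)benzyne | COCOC1=CC(OCOC)=CC#C1 | intermediate (not isolated)
14 | 2-[4-(benzyloxy)phenyl]-3,5,7-tris(methoxymethoxy)-4H-chromen-4-one | O=c1c(OCOC)c(-c2ccc(OCc3ccccc3)cc2)oc2cc(OCOC)cc(OCOC)c12 | intermediate
15 | 2-[4-(benzyloxy)phenyl]-3,5,7-trihydroxy-4H-chromen-4-one (4'-O-benzylkaempferol) | O=c1c(O)c(-c2ccc(OCc3ccccc3)cc2)oc2cc(O)cc(O)c12 | intermediate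
16 | bis(pyridinium) 4'-O-benzylkaempferol 3,7-disulfate | c1cc[nH+]cc1.c1cc[nH+]cc1.O=c1c(OS(=O)(=O)[O-])c(-c2ccc(OCc3ccccc3)cc2)oc2cc(OS(=O)(=O)[O-])cc(O)c12 | intermediate (not isolated)
17 | disodium 4'-O-benzylkaempferol 3,7-disulfate | [Na+].[Na+].O=c1c(OS(=O)(=O)[O-])c(-c2ccc(OCc3ccccc3)cc2)oc2cc(OS(=O)(=O)[O-])cc(O)c12 | intermediate
18 | disodium kaempferol 3,7-disulfate | [Na+].[Na+].O=c1c(OS(=O)(=O)[O-])c(-c2ccc(O)cc2)oc2cc(OS(=O)(=O)[O-])cc(O)c12 | intermediate
19 | kaempferol 3,7-di-O-sulfate | O=c1c(OS(=O)(=O)O)c(-c2ccc(O)cc2)oc2cc(OS(=O)(=O)O)cc(O)c12 | target

## Step count and least certain steps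

Total: 11 steps. Longest linear sequence: 9 steps (steps 1, 2, 3, 4, 7, 8, 9, 10, 11); steps 5 and 6 form the two-step side branch to 12.

**Step 7 (key step, proposed new method).**
- What may go wrong: the enolate may bond to the aryne through carbon instead of oxygen. Arynes are soft electrophiles, and even fully substituted β-keto ester enolates commonly arylate at carbon; the aryl anion then attacks the ketone and the sequence ends in acyl migration, not ring-C closure. A second risk is protonation of the O-arylated aryl anion before it reaches the ester.
- Fallback (known chemistry only): it sets out from 8, uses 10 and 11, and rejoins the route at 15.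
  - Ester 10 is saponified (LiOH, THF–H2O) to (methoxymethoxy)acetic acid F1.
  - F1 is heated with 8 and CsF in THF (sealed, 125 °C). The aryne inserts into the O–C(acyl) bond of the carboxylic acid: carboxylate O-arylation at the remote carbon, four-membered acyl capture by the aryl anion, ring opening. This is an established reaction of silylaryl triflates and should give 1-[2-hydroxy-4,6-bis(methoxymethoxy)phenyl]-2-(methoxymethoxy)ethan-1-one F2. The same C8a–O1 and C4a–C4 bonds are thus made in the precedented mode.
  - F2 is O-aroylated with 11 (NEt3, DMAP, CH2Cl2) to 2-[(methoxymethoxy)acetyl]-3,5-bis(methoxymethoxy)phenyl 4-(benzyloxy)benzoate F3.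
  - Baker–Venkataraman rearrangement (KOH, pyridine, 50 °C) gives 1-[4-(benzyloxy)phenyl]-3-[2-hydroxy-4,6-bis(methoxymethoxy)phenyl]-2-(methoxymethoxy)propane-1,3-dione F4.
  - Methanolic HCl at 50 °C then closes ring C by cyclodehydration and removes the three acetals, delivering 15.

**Step 3.**
- What may go wrong: lithiation at C4 between the two acetal oxygens may compete with lithiation at C2. An acetal may also be cleaved by the silyl triflate before it is consumed by the carbamate N–H.
- Fallback: it sets out from 2 and rejoins at 8, replacing directed metalation by halogen–metal exchange.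
  - Ortho-selective bromination (NBS, i-Pr2NH cat., CH2Cl2, 0 °C) gives 2-bromo-3,5-bis(methoxymethoxy)phenol F5. It is separated from its symmetrical para isomer at this stage, where the loss of symmetry makes the assignment simple.
  - O-Silylation with (Me3Si)2NH gives [2-bromo-3,5-bis(methoxymethoxy)phenoxy]trimethylsilane F6.
  - n-BuLi in THF at −78 °C effects bromine–lithium exchange and 1,3 O-to-C silyl migration (retro-Brook) to the lithium salt of 7. This is triflated in the same flask with Tf2O to give 8.

**Step 9.**
- What may go wrong: sulfation of the hydrogen-bonded, enolic O3 may be incomplete, or slow sulfation may begin at O5. Either gives mixtures of very polar salts that are hard to separate.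
- Fallback: it sets out from 15 and rejoins at 19, using neutral, chromatographable sulfate diesters.
  - 15 is treated with 2,2,2-trichloroethyl chlorosulfate (2.2 equiv, NEt3, DMAP, THF, 0 °C) to give 4'-O-benzylkaempferol 3,7-bis(2,2,2-trichloroethyl sulfate) F7, which is purified on silica.
  - Transfer hydrogenolysis (HCO2NH4, 10% Pd/C, MeOH) removes both trichloroethyl groups and the benzyl ether, giving diammonium kaempferol 3,7-disulfate F8.
  - F8 is acidified exactly as in step 11 to give 19.

**Step 11.**
- What may go wrong: the free aryl hydrogen sulfate may undergo acid-catalysed, self-accelerating hydrolysis during elution and concentration. Sodium may also be incompletely exchanged.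
- Fallback: it sets out from 18 and rejoins at 19 by salt metathesis, with no excess mineral acid. Aqueous BaCl2 converts 18 into barium kaempferol 3,7-disulfate F9, which is collected. F9 is suspended in ice-cold water and treated with exactly one equivalent of H2SO4, so that BaSO4 precipitates and the filtrate contains only 19. The filtrate is freeze-dried at once.

## Further compounds

F1 | step 7 | (methoxymethoxy)acetic acid | COCOCC(=O)O
F2 | step 7 | 1-[2-hydroxy-4,6-bis(methoxymethoxy)phenyl]-2-(methoxymethoxy)ethan-1-one | COCOCC(=O)c1c(O)cc(OCOC)cc1OCOC
F3 | step 7 | 2-[(methoxymethoxy)acetyl]-3,5-bis(methoxymethoxy)phenyl 4-(benzyloxy)benzoate | COCOCC(=O)c1c(OC(=O)c2ccc(OCc3ccccc3)cc2)cc(OCOC)cc1OCOC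
F4 | step 7 | 1-[4-(benzyloxy)phenyl]-3-[2-hydroxy-4,6-bis(methoxymethoxy)phenyl]-2-(methoxymethoxy)propane-1,3-dione | COCOC(C(=O)c1ccc(OCc2ccccc2)cc1)C(=O)c1c(O)cc(OCOC)cc1OCOC
F5 | step 3 | 2-bromo-3,5-bis(methoxymethoxy)phenol | COCOc1cc(O)c(Br)c(OCOC)c1
F6 | step 3 | [2-bromo-3,5-bis(methoxymethoxy)phenoxy]trimethylsilane | COCOc1cc(O[Si](C)(C)C)c(Br)c(OCOC)c1
F7 | step 9 | 4'-O-benzylkaempferol 3,7-bis(2,2,2-trichloroethyl sulfate) | O=c1c(OS(=O)(=O)OCC(Cl)(Cl)Cl)c(-c2ccc(OCc3ccccc3)cc2)oc2cc(OS(=O)(=O)OCC(Cl)(Cl)Cl)cc(O)c12
F8 | step 9 | diammonium kaempferol 3,7-disulfate | [NH4+].[NH4+].O=c1c(OS(=O)(=O)[O-])c(-c2ccc(O)cc2)oc2cc(OS(=O)(=O)[O-])cc(O)c12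
F9 | step 11 | barium kaempferol 3,7-disulfate | [Ba+2].O=c1c(OS(=O)(=O)[O-])c(-c2ccc(O)cc2)oc2cc(OS(=O)(=O)[O-])cc(O)c12
A1 | alternative 1 | methyl (E)-9-[4-(benzyloxy)phenyl]-3,5,7-trioxonon-8-enoate | COC(=O)CC(=O)CC(=O)CC(=O)/C=C/c1ccc(OCc2ccccc2)cc1
A2 | alternative 1 | 4-O-benzylnaringenin chalcone | O=C(/C=C/c1ccc(OCc2ccccc2)cc1)c1c(O)cc(O)cc1O
A3 | alternative 2 | 2-iodo-5-(methoxymethoxy)benzene-1,3-diol | COCOc1cc(O)c(I)c(O)c1
A4 | alternative 2 | carbon monoxide | [C-]#[O+]
A5 | alternative 2 | 1-(benzyloxy)-4-ethynylbenzene | C#Cc1ccc(OCc2ccccc2)cc1
A6 | alternative 2 | 4'-benzyloxy-5-hydroxy-7-(methoxymethoxy)flavone | O=c1cc(-c2ccc(OCc3ccccc3)cc2)oc2cc(OCOC)cc(O)c12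
A7 | alternative 3 | 1-[4-(benzyloxy)phenyl]-2-[(4-methoxybenzyl)oxy]ethan-1-one | COc1ccc(COCC(=O)c2ccc(OCc3ccccc3)cc2)cc1
A8 | alternative 3 | 2,4,6-trifluorobenzoyl chloride | O=C(Cl)c1c(F)cc(F)cc1F
A9 | alternative 3 | 1-[4-(benzyloxy)phenyl]-2-[(4-methoxybenzyl)oxy]-3-(2,4,6-trifluorophenyl)propane-1,3-dione | O=C(c1ccc(OCc2ccccc2)cc1)C(OCc1ccc(OC)cc1)C(=O)c1c(F)cc(F)cc1F
A10 | alternative 3 | 4'-benzyloxy-5,7-difluoro-3-(4-methoxybenzyloxy)flavone | O=c1c(OCc2ccc(OC)cc2)c(-c2ccc(OCc3ccccc3)cc2)oc2cc(F)cc(F)c12
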